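(All runs were generated by integration with made-up constants, noise included.)

Count the ligand first: these flasks get the same charges and differ in how the starting complex or the incoming ligand goes in.

| flask | starting complex | incoming ligand | remark | time |
|---|---|---|---|---|
| beta | 0.44 M | 0.44 M | run made earlier |  |
| epsilon | 0.62 M | 0.44 M | run made earlier |  |
| delta | 0.97 M | 0.44 M | run made earlier |  |
| north-west | 0.44 M | 0.440 M | everything together at the start | 40 min |
| south-west | 0.44 M (fed, over 25 min) | 0.440 M | all else is in the flask from the start; the feed brings no volume worth counting | 40 min |
| north | 0.44 M (in portions, 4, over 25 min) | 0.440 M | first portion at the start, last at 25 min | 40 min |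
| south-east | 0.44 M | 0.440 M (fed, over 25 min) | all else is in the flask from the start; the feed brings no volume worth counting | 40 min |

| run | time / min | complex with one exchanged / % | complex with two exchanged / % |
|---|---|---|---|
| beta | 3.00 | 20.7 | 21.4 |
| beta | 5.00 | 18.2 | 27.2 |
| beta | 8.00 | 15.8 | 32.6 |
| beta | 15.0 | 12.7 | 34.7 |
| beta | 25.0 | 11.5 | 35.8 |
| beta | 40.0 | 11.3 | 35.1 |
| epsilon | 3.00 | 19.0 | 15.8 |
| epsilon | 10.0 | 14.4 | 21.0 |
| epsilon | 15.0 | 12.8 | 21.6 |
| epsilon | 25.0 | 10.7 | 22.2 |
| epsilon | 40.0 | 10.4 | 21.7 |
| epsilon | 50.0 | 11.2 | 21.8 |
| delta | 4.00 | 16.5 | 11.2 |
| delta | 6.00 | 14.6 | 10.2 |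
| delta | 10.0 | 12.6 | 11.2 |
| delta | 20.0 | 9.8 | 11.2 |
| delta | 30.0 | 9.2 | 11.5 |
| delta | 50.0 | 9.4 | 10.4 |

(each reading ± 0.5 percentage points)

- the flask that comes out highest in share of complex with one exchanged in complex with one exchanged plus complex with two exchanged, or "all alike" when all lie within 1.5 percentage points (north-west / south-west / north / south-east / all alike)
- share of complex with one exchanged in complex with one exchanged plus complex with two exchanged at the end, north-west
- share of complex with one exchanged in complex with one exchanged plus complex with two exchanged at the end, south-west
- share of complex with one exchanged in complex with one exchanged plus complex with two exchanged at the end, north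
- share of complex with one exchanged in complex with one exchanged plus complex with two exchanged at the end, south-east



The readings stand flat at the end of each run, so I assume no incoming ligand remains there, which makes it the limiting reagent. Each ligand then sits in complex with one exchanged, twice over in complex with two exchanged, or somewhere unseen. Let L be c(incoming ligand)/c(starting complex) as charged, and f the final complex with two exchanged divided by L. In the beta run 1.64 is the hidden ratio r, the ligand not found per complex with one exchanged.

| run | L | f | r |
|---|---|---|---|
| beta | 1.00 | 0.351 | 1.64 |
| epsilon | 0.710 | 0.307 | 1.44 |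
| delta | 0.454 | 0.229 | 1.61 |

Since r stays put, the balance gives the share: S = g/(g + f(1 + r)), with g = 1 − 2f. North-west repeats beta, so I read 24.4%.

The bench rule says a slow feed acts like a batch holding its mean dosed amount, L/2. For south-east, the line through beta and delta then gives f = 0.240. But complex with one exchanged settles in 6.79 min, read from beta, and the feed lasts 3.68 such times, which is few. So I stop trusting the rule here and take f midway to batch, 0.295, which gives south-east 34.5%. North opens at L = 4.00, beyond every run, so I give no figure and place it and south-west below north-west.

The forecast names south-east at 27% (24.5% to 31%), with 24.4%, 15% and 15.5% for north-west, south-west and north: "Slow ligand feed keeps complex in excess".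

South-east comes out highest at 30.7%, against 24.6% in north-west, 17.6% in south-west and 16.3% in north.

    starting complex + incoming ligand → leaving ligand + complex with one exchanged (k = 0.0140 M⁻¹ s⁻¹)
    complex with one exchanged ⇌ isomer of the product (K = 1.50, k = 0.00190 s⁻¹)
    complex with one exchanged + incoming ligand → leaving ligand + complex with two exchanged (k = 0.0290 M⁻¹ s⁻¹)

My midway reckoning overshoots south-east by 3.8 percentage points. The neighbouring flask is south-east with 0.75 M of starting complex, so L = 0.587. The same line gives f = 0.226, and with r the share reckons to 47.9%. That flask gives 48.4%.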